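## The problem

Compound 20 joins a pentasubstituted benzene (ring A: C1' OMe, C2' CHO, C3' OH, C4' H, C5', C6') to a 3-methyl-8-methoxyisoquinoline through a doubly benzo-fused 2,9-dioxabicyclo[3.3.1]nonane. This core consists of ring B (C-x, O-b, C-y, C-z, C5', C6') and ring C (C-x, O-e, C6, C7, C-y, O-b), where C-x is the acetal carbon on C6', C-y the carbinol carbon on C7, C-z the acetyl-bearing methine on C5', O-e the aryl ether oxygen on C6 and O-b the bridging oxygen. There are three stereocentres: C-x (R), C-y (R) and C-z (S). C-x and C-y can only be bridged cis, so together they are one element that fixes the absolute sense of the bicycle. C-z is a second, relative element (acetyl cis to the isoquinoline bridge on ring B), and being benzylic and alpha to a ketone it can be lost by enolisation. The groups that will not stand rough treatment are the salicylaldehyde of ring A, the beta-alkoxy ketone (epimerisation at C-z, retro-oxa-Michael opening at C-y under base), the benzylic aryl acetal at C-x (ionisation in strong acid) and the basic isoquinoline nitrogen, which takes up acid catalysts. The skeleton hides a repeat: ring A with C-x and the acetonyl unit, and the isoquinoline benzo ring with C-y, C1 and the C3/C4 unit, carry the same substitution pattern, so both halves can come from one benzaldehyde building block. The feature that makes the key step possible is that H–C-x and H–C-y are 1,5-related through O-e, C6 and C7. Returning the C-y hydrogen to C-x and opening the O-b–C-x bond therefore gives a redox isomer, an eight-membered benzyl aryl ether (C-x as OCH2) with an aryl ketone at C-y.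

## Retrosynthesis

**20 from 19, 18 and 17 (no skeletal bond cut).** The formyl group is carried as a methyl ester and the phenol as an allyl ether (17). An ester is the only C2' substituent that is inert to enolates and to acid. A free or acetal-masked aldehyde would interfere with the ring closure or ionise under the acid of the key step. Allyl is chosen over a silyl ether because an aryl silyl ether next to carbonyl groups would not survive the carbonate alkylations, and because allyl is removed under near-neutral conditions at the very end. Since the ester needs a strong hydride, the ketone is reduced with it (18) and both alcohols are reoxidised with the phenol still protected (19). This asks only for standard reactions, and C-z is not epimerisable while it is a carbinol neighbour.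

**17 from 14 (O-b–C-x cut, hydrogen moved from C-y to C-x).** This is the redox disconnection described above. The neighbouring cuts, C-y–C-z (aldol) and C-x–O-e (acetalisation), are the two bonds of a stepwise union at the aldehyde level. They would leave all three stereocentres to separate control. The redox cut gives diketone 14, whose only stereocentre (C-z) is stereolabile and is therefore drawn without configuration. The forward step must move one enantiotopic benzylic hydrogen to one face of the aryl ketone and close both six-membered rings with one C–O bond.

**14 from 12 (C-y–C-z cut).** Intramolecular acylation of the benzylic ketone carbon by the isoquinoline ester closes the eight-membered ring and installs the 1,3-diketone at once. Closing the ring at the ether bond instead would pit the phenol against the diketone enol oxygen, which forms a six-membered enol ether more easily. Precursor 12 is acyclic. The forward reaction needs high dilution and a second equivalent of base.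

**12 from 10 and 11 (C-x–O-e cut).** A phenol and a primary benzylic alcohol are joined directly. This avoids an isolated electron-rich benzylic halide sitting next to a ketone oxygen. The two partners have 15 and 16 carbons and no stereocentres.

**10 and 11 from 8.** Both halves are the same keto aldehyde 8. Condensation with a nitrogen source turns its formyl and acetonyl groups into the pyridine ring (9, then 10 after deallylation). Selective reduction of the formyl group gives 11. This halves the fragment work. The forward reactions must tell aldehyde from ketone.

**8 from 4 through 5 (ArCH2–C(O)CH3 cut).** The acetyl group is added to the benzylic methyl of an o-tolualdehyde, activated as its N-tert-butyl imine. The alternative, a cross-coupling at this position, would need a halogen that the starting arene does not carry.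

**4 from 1 through 2 and 3.** One formylation of the symmetric resorcylate 1 puts the aldehyde ortho to the methyl group. The two hydroxyls then differ (para versus ortho to the formyl group) and are capped in turn with allyl and methyl.

## Roads not taken

**Alternative 1:** The cut is through C4a–C5 and C8–C8a, so the benzo ring of the isoquinoline is made last. In the forward step 2-chloro-6-methyl-3,4-pyridyne A1, released by fluoride, takes up diene A2, in which ring C carries an exocyclic methylene at C6 and a silyl ketene acetal at C7. Aromatisation gives the 1-chloro-8-hydroxyisoquinoline A3. Merits: aryne cycloadditions to oxygenated dienes are an established reaction type. The chlorine should steer the nucleophilic methylene terminus to C4 of the pyridyne, and no basic nitrogen is present before this point. Weak points: fluoride also cleaves silyl ketene acetals. A2 must already hold the bicyclic acetal and all three stereocentres, which the key step does nothing to set. After it come O-methylation, dechlorination and removal of two acetals and one acetal ether. In precedent for the bond-forming event this road is ahead of the chosen plan. The chosen plan offers in return two rings and two stereocentres from one isomerisation and a precursor made from two copies of one building block.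

**Alternative 2:** The cut is through C-y–C-z and the O-b–carbonyl bond of a lactone. The enol of homophthalic anhydride A4 adds to isoquinoline aldehyde A5 and the alkoxide acylates, giving acid A6 with ring B closed. Merits: this annulation is well precedented and catalytic enantioselective versions are known, so it is stronger than the chosen plan in precedent and in control of absolute configuration. Weak points: the aldehyde carbon of A5 is flanked by two ortho substituents. The carboxyl group must then become a methyl ketone at an epimerisable centre. C-x arrives at the ester level and has to be reduced to the lactol and closed onto the C6 phenol. Four protecting groups must come off. That is roughly twice as many steps after the key event, and A4 is a longer fragment than 8. The chosen plan answers with redox economy (C-x and C-y reach their final oxidation levels in the key step) and with the shared intermediate.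

**Alternative 3:** The cut is through C5'–C6' and C1'–C2', so ring A is made de novo. On heating, the methoxyalkyne of A7 adds across C6 and C3 of its tethered 2-pyrone, carbon dioxide is lost, and rings A and B close together to give A8. Merits: the pentasubstituted arene is formed with fully defined regiochemistry, and A8 is as close to the target as 17 is. Weak points: A7 needs ring C with C-x, C-y and C-z already in place, carrying a hydrolytically sensitive ynol ether on an acetal carbon and a pyrone next to an enolisable acetyl group. The cycloaddition needs heat that these groups and C-z may not bear, and it sets no stereocentre. It forms more carbon–carbon bonds in one step than the chosen plan does. The chosen plan buys ring A instead and uses its key step for the stereocentres.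

Key step: step 11

Assumption: methyl 2,6-dihydroxy-4-methylbenzoate (1) is taken as a purchasable resorcylate.
Assumption: the sense of induction of the chiral ligand in step 11 cannot be predicted; the antipode that gives 17 (C-x R, C-y R, C-z S) is meant.
Assumption: C-z is taken to be set under kinetic control in step 11; its position in an epimerisation equilibrium is not known, so base and strong acid are avoided once it is formed.

## Route

Step 1
Reactants: 1 methyl 2,6-dihydroxy-4-methylbenzoate
Product: 2 methyl 3-formyl-2,6-dihydroxy-4-methylbenzoate
Conditions: Cl2CHOMe (1.2 equiv), TiCl4 (2.5 equiv), CH2Cl2, 0 °C to rt; then aq. HCl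
Reagents that add atoms: dichloromethyl methyl ether, ClC(Cl)OC; water, O
Why: Rieche formylation; C3 is ortho to one hydroxyl, para to the other and equivalent to C5 by symmetry, so only one monoaldehyde can form, and the first formyl group deactivates the ring against a second.

Step 2
Reactants: 2 methyl 3-formyl-2,6-dihydroxy-4-methylbenzoate
Product: 3 methyl 3-formyl-2-hydroxy-4-methyl-6-(prop-2-enyloxy)benzoate
Conditions: allyl bromide (1.05 equiv), K2CO3 (1.1 equiv), DMF, 0 °C to rt
Reagents that add atoms: allyl bromide, C=CCBr
Why: Williamson ether synthesis; the C6 hydroxyl is para to the formyl group and has one carbonyl neighbour, whereas the C2 hydroxyl lies between formyl and ester and is held in a strong hydrogen bond to the aldehyde, so one equivalent of halide with a weak base should alkylate C6–OH first.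

Step 3
Reactants: 3 methyl 3-formyl-2-hydroxy-4-methyl-6-(prop-2-enyloxy)benzoate
Product: 4 methyl 3-formyl-2-methoxy-4-methyl-6-(prop-2-enyloxy)benzoate
Conditions: MeI (3 equiv), K2CO3 (2 equiv), DMF, 50 °C
Reagents that add atoms: iodomethane, CI
Why: Williamson methylation of the remaining chelated hydroxyl under more forcing conditions; no other nucleophilic site is left, and the allyl ether, ester and aldehyde are inert.

Step 4
Reactants: 4 methyl 3-formyl-2-methoxy-4-methyl-6-(prop-2-enyloxy)benzoate
Product: 5 methyl 3-[(E)-(tert-butylimino)methyl]-2-methoxy-4-methyl-6-(prop-2-enyloxy)benzoate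
Conditions: t-BuNH2 (3 equiv), 4 Å MS, CH2Cl2, rt; concentrate
Reagents that add atoms: tert-butylamine, CC(C)(C)N
Why: Imine condensation; the bulky aldimine masks the aldehyde against amide bases and acidifies the ortho methyl group for the next step.

Step 5
Reactants: 5 methyl 3-[(E)-(tert-butylimino)methyl]-2-methoxy-4-methyl-6-(prop-2-enyloxy)benzoate
Product: 8 methyl 3-formyl-2-methoxy-4-(2-oxopropyl)-6-(prop-2-enyloxy)benzoate, via benzylic lithio imine 6 (not isolated), via lithium hemiaminal adduct 7 (not isolated)
Conditions: LiN(i-Pr)2 (1.15 equiv), THF, −78 °C; MeC(O)N(OMe)Me (1.3 equiv), −78 to −40 °C; then 1 M aq. HCl, THF, 0 °C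
Reagents that add atoms: N-methoxy-N-methylacetamide, CC(=O)N(C)OC; water, O
Why: Lateral (benzylic) lithiation of an o-tolualdehyde tert-butylimine followed by acylation with an N-methoxy-N-methyl amide; the methyl group is ortho to the imine and para to the ester and so is the most acidic site, the chelated adduct 7 prevents double addition, and acidic work-up releases the ketone and hydrolyses the imine. The ester between two alkoxy groups is too hindered to be attacked at −78 °C.

Step 6
Reactants: 8 methyl 3-formyl-2-methoxy-4-(2-oxopropyl)-6-(prop-2-enyloxy)benzoate
Product: 9 methyl 8-methoxy-3-methyl-6-(prop-2-enyloxy)isoquinoline-7-carboxylate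
Conditions: NH3 (7 M in MeOH), rt
Reagents that add atoms: ammonia, N
Why: Classical pyridine-ring synthesis from a 1,5-dicarbonyl compound; the aldimine condenses with the ketone and loses water to give the aromatic 3-methylisoquinoline, and the hindered ester is not ammonolysed at rt.

Step 7
Reactants: 9 methyl 8-methoxy-3-methyl-6-(prop-2-enyloxy)isoquinoline-7-carboxylate
Product: 10 methyl 6-hydroxy-8-methoxy-3-methylisoquinoline-7-carboxylate
Conditions: Pd(PPh3)4 (5 mol %), morpholine (5 equiv), THF, rt
Reagents that add atoms: none
Why: Tsuji–Trost deallylation; zerovalent palladium ionises the aryl allyl ether and morpholine takes the allyl group, freeing the phenol for the ether coupling.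

Step 8
Reactants: 8 methyl 3-formyl-2-methoxy-4-(2-oxopropyl)-6-(prop-2-enyloxy)benzoate
Product: 11 methyl 3-(hydroxymethyl)-2-methoxy-4-(2-oxopropyl)-6-(prop-2-enyloxy)benzoate
Conditions: NaBH4 (0.3 equiv), EtOH/CH2Cl2 (3:7), −78 °C; then water
Reagents that add atoms: none
Why: Chemoselective borohydride reduction; at −78 °C an aldehyde is reduced much faster than a ketone and the ester is inert. Any cyclic hemiketal form of 11 reacts through the open form in step 9.

Step 9
Reactants: 11 methyl 3-(hydroxymethyl)-2-methoxy-4-(2-oxopropyl)-6-(prop-2-enyloxy)benzoate; 10 methyl 6-hydroxy-8-methoxy-3-methylisoquinoline-7-carboxylate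
Product: 12 methyl 8-methoxy-6-{[2-methoxy-3-(methoxycarbonyl)-6-(2-oxopropyl)-4-(prop-2-enyloxy)phenyl]methoxy}-3-methylisoquinoline-7-carboxylate
Conditions: PPh3 (1.3 equiv), diisopropyl azodicarboxylate (1.3 equiv), THF, 0 °C to rt
Reagents that add atoms: none
Why: Mitsunobu etherification; the phenol of 10, acidified by the ortho ester, displaces the activated primary benzylic alcohol, no benzylic halide has to be isolated beside the ketone, and the ketone alpha-hydrogens are not acidic enough to be alkylated.

Step 10
Reactants: 12 methyl 8-methoxy-6-{[2-methoxy-3-(methoxycarbonyl)-6-(2-oxopropyl)-4-(prop-2-enyloxy)phenyl]methoxy}-3-methylisoquinoline-7-carboxylate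
Product: 14 eight-membered ether diketone (ring: C-x as OCH2; O-e; C6; C7; C-y as aryl ketone; C-z as CH(COCH3); C5'; C6'; ring A with 1'-OMe; 2'-CO2Me; 3'-O-allyl), via lithium diketonate 13 (not isolated)
Conditions: LiN(SiMe3)2 (2.5 equiv), THF (0.005 M), −78 to 0 °C; then AcOH
Reagents that add atoms: none
Why: Intramolecular Claisen (Dieckmann-type) condensation; the more acidic benzylic alpha-carbon of the ketone is acylated by the isoquinoline ester, the two cis-fused arenes pre-organise the chain for the eight-membered ring, high dilution suppresses intermolecular condensation, and the second equivalent of base drives the equilibrium by forming diketonate 13. C-z is stereolabile in 14, which the next step uses.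

Step 11
Reactants: 14 eight-membered ether diketone
Product: 17 bridged acetal ester (C-x R; C-y R; C-z S; ring A with 1'-OMe; 2'-CO2Me; 3'-O-allyl), via isoquinolinium triflate 15 (not isolated), via oxocarbenium alkoxide 16 (not isolated)
Conditions: TfOH (1.0 equiv), (CH2Cl)2, 0 °C; then Sc(OTf)3 (20 mol %), Ph-pybox [2,6-bis(4-phenyl-4,5-dihydrooxazol-2-yl)pyridine] (24 mol %, using the enantiomer that gives 17), 4 Å MS, (CH2Cl)2, 40 °C; aq. NaHCO3 work-up
Reagents that add atoms: none
Why: Proposed new method: Sc(OTf)3 with the chiral pybox ligand is expected to chelate the two carbonyl oxygens of the diketo form of 15, which holds the acetyl group syn to the aryl ketone oxygen and makes C-y strongly electrophilic; the inward benzylic hydrogen on C-x, whose cation is stabilised by the ortho methoxy and para allyloxy groups of ring A and by O-e, then moves suprafacially across the ring to C-y through a six-membered transition state (1,5-hydride shift) to give 16. After a flip of the medium ring the scandium alkoxide adds to the oxocarbenium carbon, and this single transannular O-b–C-x bond closes ring C (6-endo-trig with respect to the C-x=O-e bond) and ring B (6-exo-trig) together. The closest known reactions are Lewis-acid-catalysed 1,5-hydride shift/cyclisations of benzylic ethers onto carbonyl and alkylidene-malonate acceptors, including enantioselective cases with chelating acceptors, and transannular 1,5-hydride shifts in eight-membered rings; none joins the two or uses the aryl ketone of a 1,3-diketone as acceptor. C-y is set by the ketone face that receives the hydride (the pro-R hydrogen of the OCH2 group to the Si face), which the ligand must choose between the two mirror-image chelates of the rapidly racemising diketone (a dynamic kinetic asymmetric transformation); C-x follows because only the cis bridge can form. C-z is set relative to C-y by the chelate: with the acetyl group syn to the ketone oxygen and C5' on the face that delivers the hydride, the acetyl group ends cis to the isoquinoline bridge, as in the target. The step needs chemoselectivity for the aryl ketone over the acetyl ketone, which is also 1,5 to the donor; the aryl ketone is twisted out of conjugation and sits on the electron-poor isoquinolinium ring, only its hydride adduct can collapse to a strain-free bicyclic acetal, and hydride transfer to the acetyl group should be reversible. Forming the triflate salt first keeps the nitrogen from binding the catalyst and from turning the diketone into an unreactive scandium diketonate.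

Step 12
Reactants: 17 bridged acetal ester
Product: 18 bridged acetal diol (2'-CH2OH; C-z bearing CH(OH)CH3 as a mixture of carbinol epimers; 3'-O-allyl; C-x R; C-y R; C-z R by change of priorities, same geometry as in 17)
Conditions: LiAlH4 (3 equiv), THF, 0 °C; aq. NaOH work-up
Reagents that add atoms: none
Why: LiAlH4 reduction of the hindered ester to the benzylic alcohol together with the ketone; acetal and allyl ether are inert to hydride, C-z stops being epimerisable, and the new carbinol centre does not matter because it is reoxidised.

Step 13
Reactants: 18 bridged acetal diol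
Product: 19 bridged acetal keto aldehyde (2'-CHO; acetyl on C-z; 3'-O-allyl; C-x R; C-y R; C-z S)
Conditions: Dess–Martin periodinane (3 equiv), pyridine (6 equiv), CH2Cl2, 0 °C to rt
Reagents that add atoms: none
Why: Dess–Martin oxidation of both alcohols under buffered, non-basic conditions, so C-z is not epimerised and the beta-alkoxy ketone is not opened; the phenol is still protected, which avoids quinone formation.

Step 14
Reactants: 19 bridged acetal keto aldehyde
Product: 20 target CNP0584953.1 (C-x R; C-y R; C-z S)
Conditions: Pd(PPh3)4 (5 mol %), 4-MeC6H4SO2H (1.5 equiv), THF, rt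
Reagents that add atoms: none
Why: Tsuji–Trost deallylation with a sulfinic acid as allyl acceptor; the near-neutral conditions leave the aldehyde, the ketone, C-z and the acetal untouched.

## Compound list

1 | methyl 2,6-dihydroxy-4-methylbenzoate | COC(=O)c1c(O)cc(C)cc1O | starting material
2 | methyl 3-formyl-2,6-dihydroxy-4-methylbenzoate | COC(=O)c1c(O)cc(C)c(C=O)c1O | intermediate
3 | methyl 3-formyl-2-hydroxy-4-methyl-6-(prop-2-enyloxy)benzoate | COC(=O)c1c(OCC=C)cc(C)c(C=O)c1O | intermediate
4 | methyl 3-formyl-2-methoxy-4-methyl-6-(prop-2-enyloxy)benzoate | COC(=O)c1c(OCC=C)cc(C)c(C=O)c1OC | intermediate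
5 | methyl 3-[(E)-(tert-butylimino)methyl]-2-methoxy-4-methyl-6-(prop-2-enyloxy)benzoate | COC(=O)c1c(OCC=C)cc(C)c(/C=N/C(C)(C)C)c1OC | intermediate
6 | benzylic lithio derivative of 5 (lithium on the 4-CH2 group) | COC(=O)c1c(OCC=C)cc(C[Li])c(/C=N/C(C)(C)C)c1OC | intermediate (not isolated)
7 | lithium hemiaminal adduct of 6 with N-methoxy-N-methylacetamide | COC(=O)c1c(OCC=C)cc(CC(C)(O[Li])N(C)OC)c(/C=N/C(C)(C)C)c1OC | intermediate (not isolated)
8 | methyl 3-formyl-2-methoxy-4-(2-oxopropyl)-6-(prop-2-enyloxy)benzoate | COC(=O)c1c(OCC=C)cc(CC(C)=O)c(C=O)c1OC | intermediate
9 | methyl 8-methoxy-3-methyl-6-(prop-2-enyloxy)isoquinoline-7-carboxylate | COC(=O)c1c(OCC=C)cc2cc(C)ncc2c1OC | intermediate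
10 | methyl 6-hydroxy-8-methoxy-3-methylisoquinoline-7-carboxylate | COC(=O)c1c(O)cc2cc(C)ncc2c1OC | intermediate
11 | methyl 3-(hydroxymethyl)-2-methoxy-4-(2-oxopropyl)-6-(prop-2-enyloxy)benzoate | COC(=O)c1c(OCC=C)cc(CC(C)=O)c(CO)c1OC | intermediate
12 | methyl 8-methoxy-6-{[2-methoxy-3-(methoxycarbonyl)-6-(2-oxopropyl)-4-(prop-2-enyloxy)phenyl]methoxy}-3-methylisoquinoline-7-carboxylate | COC(=O)c1c(OCC=C)cc(CC(C)=O)c(COc2cc3cc(C)ncc3c(OC)c2C(=O)OC)c1OC | intermediate
13 | lithium enolate (diketonate) of 14 | COc1c(C(=O)OC)c(OCC=C)cc2c1COc1cc3cc(C)ncc3c(OC)c1C(=O)C2=C(C)O[Li] | intermediate (not isolated)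
14 | eight-membered ether diketone: C-x as OCH2 between C6' and O-e, aryl ketone at C-y on C7, C-z as CH(COCH3) on C5', stereolabile and in equilibrium with its enols; ring A 1'-OMe, 2'-CO2Me, 3'-O-allyl | COc1c(C(=O)OC)c(OCC=C)cc2c1COc1cc3cc(C)ncc3c(OC)c1C(=O)C2C(C)=O | intermediate
15 | N-protonated 14 as its trifluoromethanesulfonate | COc1c(C(=O)OC)c(OCC=C)cc2c1COc1cc3cc(C)[nH+]cc3c(OC)c1C(=O)C2C(C)=O.[O-]S(=O)(=O)C(F)(F)F | intermediate (not isolated)
16 | oxocarbenium alkoxide after hydride shift (C-x=O-e cation, C-y alkoxide bound to scandium; C-y R, C-z S; drawn without metal and N-proton) | COc1c(C(=O)OC)c(OCC=C)cc2c1C=[O+]c1cc3cc(C)ncc3c(OC)c1[C@H]([O-])[C@H]2C(C)=O | intermediate (not isolated)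
17 | bridged acetal ester: rings B and C closed, 2'-CO2Me, 3'-O-allyl, acetyl on C-z cis to the isoquinoline bridge (C-x R, C-y R, C-z S) | COc1c(C(=O)OC)c(OCC=C)cc2c1[C@H]1Oc3cc4cc(C)ncc4c(OC)c3[C@H](O1)[C@H]2C(C)=O | intermediate
18 | bridged acetal diol: 2'-CH2OH, CH(OH)CH3 on C-z (carbinol epimers), 3'-O-allyl (C-x R, C-y R, C-z R) | COc1c(CO)c(OCC=C)cc2c1[C@H]1Oc3cc4cc(C)ncc4c(OC)c3[C@H](O1)[C@H]2C(C)O | intermediate
19 | bridged acetal keto aldehyde: 2'-CHO, acetyl on C-z, 3'-O-allyl (C-x R, C-y R, C-z S) | COc1c(C=O)c(OCC=C)cc2c1[C@H]1Oc3cc4cc(C)ncc4c(OC)c3[C@H](O1)[C@H]2C(C)=O | intermediate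
20 | CNP0584953.1 (C-x R, C-y R, C-z S) | COc1c(C=O)c(O)cc2c1[C@H]1Oc3cc4cc(C)ncc4c(OC)c3[C@H](O1)[C@H]2C(C)=O | target

## Step count and least certain steps

Total: 14 steps. Longest linear sequence: 13 steps (steps 1–7 and 9–14). Key step: step 11.

**Step 11 (key step).** The likely failures are: hydride transfer to the acetyl carbonyl instead of the aryl ketone; loss of catalyst to the nitrogen if protonation is incomplete; poor discrimination between the two mirror-image chelates; interception of the oxocarbenium ion by water; and epimerisation at C-z after closure. The fallback uses known chemistry, sets out from 9 and 11 and returns at 17. Ester 9 is reduced with LiAlH4 to [8-methoxy-3-methyl-6-(prop-2-enyloxy)isoquinolin-7-yl]methanol F1, oxidised with MnO2 to aldehyde F2 and deallylated (Pd(PPh3)4, morpholine) to hydroxy aldehyde F3. Mitsunobu coupling of F3 with 11 gives ether keto aldehyde F4. A base-mediated intramolecular aldol addition closes the eight-membered ring to beta-hydroxy ketone F5, in which C-y is already at the alcohol level. DDQ then oxidises the electron-rich benzylic ether CH2 to the oxocarbenium ion, which the C-y hydroxyl traps across the ring; this is the known oxidative acetalisation of alkoxybenzyl ethers bearing a nearby hydroxyl group. After separation of the C-z epimers (the unwanted one can be re-equilibrated through its enolate) this gives 17 as the racemate, that is, together with its enantiomer F6. Resolution on a chiral stationary phase, or by crystallising a salt of the basic nitrogen with a tartaric acid derivative, delivers 17.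

**Step 10.** The likely failures are no attack on the doubly ortho-substituted ester, intermolecular condensation, and vinylogous elimination of the isoquinolinoxide from the benzylic enolate. The fallback sets out from 9 and returns at 14. Saponification (LiOH) gives acid F7, which is esterified with phenol (DCC, DMAP) to phenyl ester F8 and deallylated to phenol F9. Mitsunobu coupling with 11 gives ether F10. Its aryl ester is a much better acyl donor, so the ring can be closed by soft enolisation (MgBr2·OEt2, i-Pr2NEt) or with LiN(SiMe3)2 at −78 °C to give 14.

**Step 8.** The likely failures are reduction of the ketone alongside the hindered aldehyde, and cyclisation or dehydration of the hydroxy ketone on handling. The fallback sets out from 8 and returns at 11. Both carbonyls are reduced (NaBH4, MeOH, 0 °C) to diol F11. The primary alcohol is silylated selectively (t-BuMe2SiCl, imidazole) to F12, the secondary alcohol is oxidised (Dess–Martin periodinane) to ketone F13, and HF·pyridine frees 11.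

**Step 5.** The likely failures are proton transfer from the acylating amide to the benzylic anion, attack on an ester, and incomplete metalation. The fallback sets out from 4 and returns at 8; it moves the chemistry to the classical o-toluate anion. Pinnick oxidation gives acid F14 and methylation (MeI, K2CO3) gives diester F15. Lateral lithiation with LiN(i-Pr)2 and acylation with N-methoxy-N-methylacetamide gives keto diester F16, which closes under acid to the 3-methylisocoumarin F17. Half-reduction of this enol lactone with i-Bu2AlH (1 equiv, −78 °C) gives the lactol, the ring tautomer of 8.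

**Step 2.** The likely failure is alkylation at the wrong hydroxyl or at both. The fallback sets out from 1 and returns at 3 by reversing the order. Symmetric 1 is mono-allylated to F18 (only one mono-ether is possible; unreacted 1 is recycled). Magnesium-mediated ortho-formylation (MgCl2, Et3N, paraformaldehyde) then places the aldehyde next to the one free hydroxyl, giving 3.

## Further compounds

F1 | step 11 | [8-methoxy-3-methyl-6-(prop-2-enyloxy)isoquinolin-7-yl]methanol | OCc1c(OCC=C)cc2cc(C)ncc2c1OC
F2 | step 11 | 8-methoxy-3-methyl-6-(prop-2-enyloxy)isoquinoline-7-carbaldehyde | O=Cc1c(OCC=C)cc2cc(C)ncc2c1OC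
F3 | step 11 | 6-hydroxy-8-methoxy-3-methylisoquinoline-7-carbaldehyde | O=Cc1c(O)cc2cc(C)ncc2c1OC
F4 | step 11 | methyl 3-{[(7-formyl-8-methoxy-3-methylisoquinolin-6-yl)oxy]methyl}-2-methoxy-4-(2-oxopropyl)-6-(prop-2-enyloxy)benzoate | COC(=O)c1c(OCC=C)cc(CC(C)=O)c(COc2cc3cc(C)ncc3c(OC)c2C=O)c1OC
F5 | step 11 | eight-membered beta-hydroxy ketone (C-y as CHOH, C-z as CH(COCH3), racemic diastereomer mixture) | COc1c(C(=O)OC)c(OCC=C)cc2c1COc1cc3cc(C)ncc3c(OC)c1C(O)C2C(C)=O
F6 | step 11 | enantiomer of 17 (C-x S, C-y S, C-z R) | COc1c(C(=O)OC)c(OCC=C)cc2c1[C@@H]1Oc3cc4cc(C)ncc4c(OC)c3[C@@H](O1)[C@@H]2C(C)=O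
F7 | step 10 | 8-methoxy-3-methyl-6-(prop-2-enyloxy)isoquinoline-7-carboxylic acid | OC(=O)c1c(OCC=C)cc2cc(C)ncc2c1OC
F8 | step 10 | phenyl 8-methoxy-3-methyl-6-(prop-2-enyloxy)isoquinoline-7-carboxylate | O=C(Oc1ccccc1)c1c(OCC=C)cc2cc(C)ncc2c1OC
F9 | step 10 | phenyl 6-hydroxy-8-methoxy-3-methylisoquinoline-7-carboxylate | O=C(Oc1ccccc1)c1c(O)cc2cc(C)ncc2c1OC
F10 | step 10 | phenyl 8-methoxy-6-{[2-methoxy-3-(methoxycarbonyl)-6-(2-oxopropyl)-4-(prop-2-enyloxy)phenyl]methoxy}-3-methylisoquinoline-7-carboxylate | COC(=O)c1c(OCC=C)cc(CC(C)=O)c(COc2cc3cc(C)ncc3c(OC)c2C(=O)Oc2ccccc2)c1OC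
F11 | step 8 | methyl 3-(hydroxymethyl)-4-(2-hydroxypropyl)-2-methoxy-6-(prop-2-enyloxy)benzoate | COC(=O)c1c(OCC=C)cc(CC(C)O)c(CO)c1OC
F12 | step 8 | methyl 3-{[tert-butyl(dimethyl)silyl]oxymethyl}-4-(2-hydroxypropyl)-2-methoxy-6-(prop-2-enyloxy)benzoate | COC(=O)c1c(OCC=C)cc(CC(C)O)c(CO[Si](C)(C)C(C)(C)C)c1OC
F13 | step 8 | methyl 3-{[tert-butyl(dimethyl)silyl]oxymethyl}-2-methoxy-4-(2-oxopropyl)-6-(prop-2-enyloxy)benzoate | COC(=O)c1c(OCC=C)cc(CC(C)=O)c(CO[Si](C)(C)C(C)(C)C)c1OC
F14 | step 5 | 2-methoxy-3-(methoxycarbonyl)-6-methyl-4-(prop-2-enyloxy)benzoic acid | COC(=O)c1c(OCC=C)cc(C)c(C(=O)O)c1OC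
F15 | step 5 | dimethyl 2-methoxy-4-methyl-6-(prop-2-enyloxy)benzene-1,3-dicarboxylate | COC(=O)c1c(OCC=C)cc(C)c(C(=O)OC)c1OC
F16 | step 5 | dimethyl 2-methoxy-4-(2-oxopropyl)-6-(prop-2-enyloxy)benzene-1,3-dicarboxylate | COC(=O)c1c(OCC=C)cc(CC(C)=O)c(C(=O)OC)c1OC
F17 | step 5 | methyl 8-methoxy-3-methyl-1-oxo-6-(prop-2-enyloxy)-1H-isochromene-7-carboxylate | COC(=O)c1c(OCC=C)cc2cc(C)oc(=O)c2c1OC
F18 | step 2 | methyl 2-hydroxy-4-methyl-6-(prop-2-enyloxy)benzoate | COC(=O)c1c(O)cc(C)cc1OCC=C
A1 | alternative 1 | 2-chloro-6-methyl-3,4-pyridyne | CC1=CC#CC(Cl)=N1
A2 | alternative 1 | ring C diene: bicyclic acetal with exocyclic methylene at C6 and methyl trimethylsilyl ketene acetal at C7, ring A as dioxolane and methoxymethyl ether, acetyl as dioxolane | COc1c(C3OCCO3)c(OCOC)cc2c1[C@H]1OC(=C)C(=C(OC)O[Si](C)(C)C)[C@H](O1)[C@H]2C1(C)OCCO1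
A3 | alternative 1 | 1-chloro-8-hydroxyisoquinoline form of the masked skeleton | COc1c(C3OCCO3)c(OCOC)cc2c1[C@H]1Oc3cc4cc(C)nc(Cl)c4c(O)c3[C@H](O1)[C@H]2C1(C)OCCO1
A4 | alternative 2 | ring A homophthalic anhydride (dioxolane, methoxymethyl ether) | COc1c(C2OCCO2)c(OCOC)cc2c1C(=O)OC(=O)C2
A5 | alternative 2 | 8-methoxy-6-(methoxymethoxy)-3-methylisoquinoline-7-carbaldehyde | O=Cc1c(OCOC)cc2cc(C)ncc2c1OC
A6 | alternative 2 | 3-(isoquinolin-7-yl)-1-oxoisochroman-4-carboxylic acid | COc1c(C3OCCO3)c(OCOC)cc2c1C(=O)O[C@@H](c1c(OCOC)cc3cc(C)ncc3c1OC)[C@H]2C(=O)O
A7 | alternative 3 | 2-pyrone tethered through C-z to ring C bearing a methoxyethynyl group on C-x | COC#C[C@H]1Oc2cc3cc(C)ncc3c(OC)c2[C@H](O1)[C@@H](C(C)=O)c1cc(OCOC)c(C(=O)OC)c(=O)o1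
A8 | alternative 3 | pentacyclic skeleton with ring A as methyl ester and methoxymethyl ether | COc1c(C(=O)OC)c(OCOC)cc2c1[C@H]1Oc3cc4cc(C)ncc4c(OC)c3[C@H](O1)[C@H]2C(C)=O
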